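# Proposed total synthesis of CNP0186101.1 (31) by convergent SN2′ union of two C16 halves at the quaternary carbon

## The problem

1. Atom labels: C1=C2 is the vinyl group, C3 the quaternary carbon, C5=C6 the E-disubstituted alkene, C7 the methyl-bearing carbon next to it, C11=C12 the E-trisubstituted alkene, C16 the methyl-bearing carbon next to the isopropenyl group (C18=C20), C21–C22 the ethylene tether, and C1′ (tether), C2′ (CMe2), C3′ (CHMe), C6′ (C=CH2) the ring atoms; methyl carbons take the missing numbers.
2. Target 31 is a C32H54 hydrocarbon with one cyclohexane, five C=C bonds and five stereocentres (3S, 7S, 16R, 1′S, 3′S). It has no heteroatom, so every C–C bond must be made by chemistry that leaves no functional group behind.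
3. The hardest atom is C3: an all-carbon quaternary stereocentre carrying methyl, vinyl, an (E)-alkenyl group and the tether, with 16 carbons on either side of the C3–C5 bond.
4. The feature that makes the key step possible: C3 lies in no ring and is the sp3 carbon of a 1,4-diene. It is allylic to the terminal C1=C2 bond and bonded to the sp2 carbon C5 of an E-1,2-disubstituted alkene. This is the retron of an SN2′ substitution of a γ,γ-disubstituted allyl electrophile by an (E)-alkenyl metal made from a terminal alkyne.
5. The stereocentres fall into three groups that cannot control each other: C3/C7, the remote C16, and the ring pair C1′/C3′ (trans across C2′). Only inside the ring can one centre steer another.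
6. In the ring, the bond from C1′ to the tether lies next to the quaternary C2′, and the exocyclic alkene must end at C6′ and nowhere else.
7. The exocyclic methylene, the isopropenyl group and the skipped diene do not survive strong acid (alkene migration, cation–olefin cyclisation). The allylic and propargylic methine centres C7 and C16 can be lost by base- or metal-hydride-induced alkene migration.

## Retrosynthesis

**C3–C5, with allylic transposition.** Target 31 is cut into the E-trisubstituted allylic phosphate 15 (C1–C4, tether and ring, 16 carbons) and the (E)-alkenylalane 30, made in the flask from terminal alkyne 29 (C5–C20, 16 carbons). A cut at C3–C21 or C3–C2 would leave the 1,4-diene on one fragment and a small piece on the other. The C3–C5 cut halves the molecule and puts the ring centres on 15 and C7/C16 on 29. C3 is created in the union itself, and the vinyl group appears as the transposed allyl unit. The forward reaction must be SN2′-selective, transfer alkenyl rather than isobutyl, keep the E geometry and choose one face of C3 under catalyst control.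

**Phosphate 15 to alkyne 12.** The C2=C3 alkene of 15 comes from alcohol 14, made by syn-methylalumination of alkyne 12 and trapping of alkenylalane 13 with formaldehyde. A carbonyl olefination of ketone 10 would give E/Z mixtures; carbometalation gives one geometry.

**Alkyne 12 to ketone 10, then C1′–C22.** Alkyne 12 comes from methyl ketone 10 through enol phosphate 11. Ketone 10 is cut at the hindered C1′–C22 bond into allylsilane 7 and but-3-en-2-one 8 (Hosomi–Sakurai addition through titanium enolate 9). This one cut forms the bond next to the quaternary carbon, fixes the alkene as exocyclic at C6′ and sets C1′ relative to C3′. A cuprate SN2′ or an enolate alkylation would have to fight the neopentyl position and would not fix the alkene position.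

**Allylsilane 7 to enone 4.** Allylsilane 7 comes from enol triflate 6. The triflate regiochemistry (double bond towards the gem-dimethyl carbon) is dictated by conjugate addition of a methyl cuprate to enone 4 and trapping of enolate 5. The same step creates C2′.

**Enone 4 to anisole 1 (dearomatisation).** The single stereocentre of 4 comes from enantioselective isomerisation of the achiral β,γ-enone 3, which is the hydrolysed Birch product (diene 2) of 3,4-dimethylanisole 1. The arene supplies all six ring carbons and two of the three ring methyls.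

**Alkyne 29 at C14–C15.** Alkyne 29 is cut into allylic bromide 27 and Grignard reagent 28 (from bromide 22). This sp3–sp3 cut leaves the C11=C12 geometry to a chiral-pool terpene and separates C7 from C16, so each centre is made where it is easiest.

**Bromide 27 to (S)-citronellal 23.** Bromide 27 comes from alcohol 26, the product of E-selective allylic oxidation of enyne 25. Enyne 25 is (S)-citronellal 23 with the CH2–CHO unit turned into C≡CH (through enol nonaflate 24). Citronellal supplies C7 and the trisubstituted alkene.

**Bromide 22 to auxiliary 16.** Bromide 22 comes from alcohol 21 and imide 20. The C16 centre and the isopropenyl group arise together in the deconjugative methylation of imide 18 (through dienolate 19). Imide 18 is made from oxazolidinone 16 and acid chloride 17.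

## Roads not taken

**Alternative 1:** Johnson–Claisen rearrangement (the most obvious route). Cut C3–C2; the vinyl group is carried as CH2CO2Et. The secondary allylic alcohol A1 (6S carbinol, E-alkene) would rearrange with triethyl orthoacetate through a chair to ester A2, with 1,3-chirality transfer to C3 and formation of the E C5=C6 bond.
- It needs a sacrificial carbinol stereocentre at C6, set against C7.
- A1 must be assembled linearly, by adding an alkenyl metal from 12 to the epimerisable α-methyl aldehyde A3.
- Three more steps are needed to turn CH2CO2Et into vinyl.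
- The chosen SN2′ step needs no sacrificial centre, joins two finished halves and delivers the vinyl group directly.

**Alternative 2:** Julia–Kocienski olefination at C5=C6. Cut the E-alkene into the α-quaternary aldehyde A4 and the tetrazolyl sulfone A5.
- The quaternary centre is only moved onto a small fragment, where methyl, vinyl and CH2 must still be told apart by a separate asymmetric method.
- The aldehyde is neopentylic and the sulfone β-branched, a poor pairing for rate and E selectivity.
- The chosen plan makes C3 and the C3–C5 bond in one event.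

**Alternative 3:** Biomimetic cation–olefin cyclisation. Cut C1′–C2′ and close the ring last from the open-chain hexaene A6 with a Brønsted or Lewis acid.
- Both chain ends of A6 carry the same isopropenyl/trisubstituted-alkene motif, so the acid cannot select one terminus.
- A chair closure of the E-alkene gives the tether and C3′-methyl cis, not the trans arrangement of 31.
- Loss of the proton is not confined to the exocyclic position.
- The skipped diene at C3 would not survive the acid.
- The chosen plan sets the ring stereochemistry and the exocyclic alkene on a C14 fragment.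

Key step: step 17

Assumption (chemistry): the sense of induction of the chiral catalysts in steps 2 and 17 follows that of their substrate classes. Both catalysts are available in mirror-image or pseudo-enantiomeric form, so either sense can be served once confirmed on the actual substrate.

## Steps

**Step 1**
Reactants: 1 3,4-dimethylanisole
Product: 3 3,4-dimethylcyclohex-3-en-1-one, via Birch diene 2 (not isolated)
Conditions: Li, NH3(l), THF, t-BuOH, −78 to −33 °C; then (CO2H)2, MeOH/H2O, 23 °C
Reagents that add atoms: water, O
Why: Birch reduction of an anisole leaves the methoxy and alkyl groups on the two remaining double bonds; mild acid hydrolyses only the enol ether, so the tetrasubstituted alkene stays out of conjugation and no stereocentre is formed yet.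

**Step 2**
Reactants: 3 3,4-dimethylcyclohex-3-en-1-one
Product: 4 (4S)-3,4-dimethylcyclohex-2-en-1-one
Conditions: 9-amino-9-deoxy-epi-cinchona primary–tertiary diamine catalyst (10 mol %), carboxylic acid co-catalyst, toluene, −25 to 23 °C
Reagents that add atoms: none
Why: Enantioselective isomerisation of a cyclohex-3-enone to the conjugated enone by iminium–base catalysis: the primary amine forms the dienamine and the protonated quinuclidine delivers the proton to one face of C4. This sets the one ring stereocentre obtained from a catalyst; the pseudo-enantiomer giving (S) is used.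

**Step 3**
Reactants: 4 (4S)-3,4-dimethylcyclohex-2-en-1-one
Product: 6 (4S)-3,3,4-trimethylcyclohex-1-en-1-yl trifluoromethanesulfonate, via lithium enolate 5 (not isolated)
Conditions: Me2CuLi (from CuI and MeLi), Et2O, −20 to 0 °C; then PhNTf2, THF, −78 to 23 °C
Reagents that add atoms: lithium dimethylcuprate, [Li+].C[Cu-]C; N-phenylbis(trifluoromethanesulfonimide), O=S(=O)(N(c1ccccc1)S(=O)(=O)C(F)(F)F)C(F)(F)F
Why: Conjugate addition of a lithium dialkylcuprate creates the gem-dimethyl carbon (no new stereocentre) and leaves the enolate on the side of that carbon. O-Sulfonylation fixes this regiochemistry as the enol triflate, which deprotonation of the ketone would not give.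

**Step 4**
Reactants: 6 (4S)-3,3,4-trimethylcyclohex-1-en-1-yl trifluoromethanesulfonate
Product: 7 trimethyl{[(4S)-3,3,4-trimethylcyclohex-1-en-1-yl]methyl}silane
Conditions: Me3SiCH2MgCl, Pd(PPh3)4 (5 mol %), THF, 0 to 23 °C
Reagents that add atoms: (trimethylsilyl)methylmagnesium chloride, C[Si](C)(C)C[Mg]Cl
Why: Kumada–Corriu coupling of an enol triflate with the silylmethyl Grignard reagent is the standard route to 2-substituted allylsilanes; the stereocentre is not touched.

**Step 5**
Reactants: 7 trimethyl{[(4S)-3,3,4-trimethylcyclohex-1-en-1-yl]methyl}silane; 8 but-3-en-2-one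
Product: 10 4-[(1S,3S)-2,2,3-trimethyl-6-methylidenecyclohexyl]butan-2-one, via titanium enolate 9 (not isolated)
Conditions: TiCl4 (1.1 equiv), CH2Cl2, −78 °C; aq NaHCO3
Reagents that add atoms: none
Why: Hosomi–Sakurai conjugate allylation: the TiCl4-activated enone attacks the ring CH next to the gem-dimethyl carbon, and loss of silicon from the β-silyl cation can only leave the double bond exocyclic. With the ring methyl equatorial in the half-chair, the pseudoaxial methyl of CMe2 shields one face and axial attack on the other gives the chain trans to the C3′ methyl (1S,3S).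

**Step 6**
Reactants: 10 4-[(1S,3S)-2,2,3-trimethyl-6-methylidenecyclohexyl]butan-2-one
Product: 12 4-[(1S,3S)-2,2,3-trimethyl-6-methylidenecyclohexyl]but-1-yne, via enol phosphate 11 (not isolated)
Conditions: LiN(i-Pr)2 (1.05 equiv), THF, −78 °C; ClP(O)(OEt)2, −78 to 23 °C; LiN(i-Pr)2 (2.3 equiv), −78 to 23 °C; H2O
Reagents that add atoms: none
Why: Kinetic deprotonation of the methyl ketone at CH3, O-phosphorylation and amide-induced elimination of the enol phosphate (methyl ketone to terminal alkyne); no stereocentre is involved and the exocyclic alkene is inert to amide base.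

**Step 7**
Reactants: 12 4-[(1S,3S)-2,2,3-trimethyl-6-methylidenecyclohexyl]but-1-yne
Product: 14 (2E)-3-methyl-5-[(1S,3S)-2,2,3-trimethyl-6-methylidenecyclohexyl]pent-2-en-1-ol, via alkenylalane 13 (not isolated)
Conditions: AlMe3 (2.5 equiv), Cp2ZrCl2 (0.25 equiv), CH2Cl2, 0 to 23 °C; then (CH2O)n, THF, 0 to 23 °C
Reagents that add atoms: trimethylaluminium, C[Al](C)C; formaldehyde (as paraformaldehyde), C=O
Why: Zirconium-catalysed methylalumination of a terminal alkyne is syn and puts aluminium on the terminal carbon, so trapping with formaldehyde should give only the (E)-3-methyl allylic alcohol; the 1,1-disubstituted ring alkene does not react.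

**Step 8**
Reactants: 14 (2E)-3-methyl-5-[(1S,3S)-2,2,3-trimethyl-6-methylidenecyclohexyl]pent-2-en-1-ol
Product: 15 diethyl (2E)-3-methyl-5-[(1S,3S)-2,2,3-trimethyl-6-methylidenecyclohexyl]pent-2-en-1-yl phosphate
Conditions: ClP(O)(OEt)2, Et3N, DMAP (cat.), CH2Cl2, 0 °C
Reagents that add atoms: diethyl chlorophosphate, CCOP(=O)(Cl)OCC
Why: O-Phosphorylation of a primary allylic alcohol; the phosphate is the leaving group that the copper-catalysed SN2′ step needs.

**Step 9**
Reactants: 16 (4S)-4-benzyl-1,3-oxazolidin-2-one; 17 3-methylbut-2-enoyl chloride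
Product: 18 (4S)-4-benzyl-3-(3-methylbut-2-enoyl)-1,3-oxazolidin-2-one
Conditions: n-BuLi, THF, −78 °C; then 17, −78 to 0 °C
Reagents that add atoms: none
Why: N-Acylation of the lithiated oxazolidinone with an acid chloride.

**Step 10**
Reactants: 18 (4S)-4-benzyl-3-(3-methylbut-2-enoyl)-1,3-oxazolidin-2-one
Product: 20 (4S)-4-benzyl-3-[(2S)-2,3-dimethylbut-3-enoyl]-1,3-oxazolidin-2-one, via sodium dienolate 19 (not isolated)
Conditions: NaN(SiMe3)2, THF, −78 °C; MeI, −78 to −40 °C
Reagents that add atoms: iodomethane, CI
Why: Deconjugative alkylation: γ-deprotonation gives the chelated Z-dienolate, which is methylated at the α-carbon on the face opposite the benzyl group (Evans-type auxiliary control). This sets the future C16 and creates the isopropenyl group in the same event.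

**Step 11**
Reactants: 20 (4S)-4-benzyl-3-[(2S)-2,3-dimethylbut-3-enoyl]-1,3-oxazolidin-2-one
Product: 21 (2S)-2,3-dimethylbut-3-en-1-ol
Conditions: LiBH4, H2O (1 equiv), Et2O, 0 °C
Reagents that add atoms: none
Why: Reductive cleavage of the N-acyl oxazolidinone with borohydride gives the primary alcohol without enolising the α-stereocentre and returns the auxiliary.

**Step 12**
Reactants: 21 (2S)-2,3-dimethylbut-3-en-1-ol
Product: 22 (3S)-4-bromo-2,3-dimethylbut-1-ene
Conditions: Ph3PBr2, imidazole, CH2Cl2, 0 °C
Reagents that add atoms: dibromotriphenylphosphorane, BrP(Br)(c1ccccc1)(c1ccccc1)c1ccccc1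
Why: Appel-type bromination of a primary alcohol through the alkoxyphosphonium salt; the neutral, buffered conditions avoid migration of the 1,1-disubstituted alkene, and the stereocentre is not a reacting atom.

**Step 13**
Reactants: 23 (S)-citronellal
Product: 25 (3S)-3,7-dimethyloct-6-en-1-yne, via enol nonaflate 24 (not isolated)
Conditions: n-C4F9SO2F, phosphazene base P2-Et (2.2 equiv), DMF, −30 to 23 °C
Reagents that add atoms: none
Why: One-pot aldehyde-to-alkyne conversion: the enolate is O-sulfonylated to the 1-alkenyl nonaflate and a second equivalent of base eliminates nonaflate. The methyl-bearing centre is not deprotonated and becomes the propargylic centre C7 (S).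

**Step 14**
Reactants: 25 (3S)-3,7-dimethyloct-6-en-1-yne
Product: 26 (2E,6S)-2,6-dimethyloct-2-en-7-yn-1-ol
Conditions: SeO2 (0.3 equiv), t-BuOOH (3 equiv), salicylic acid (0.1 equiv), CH2Cl2, 23 °C
Reagents that add atoms: tert-butyl hydroperoxide, CC(C)(C)OO
Why: SeO2-catalysed allylic oxidation (ene reaction, then 2,3-sigmatropic shift) attacks the trisubstituted alkene at the methyl group trans to the chain and gives the (E)-allylic alcohol; the terminal alkyne and its tertiary propargylic C–H react much more slowly.

**Step 15**
Reactants: 26 (2E,6S)-2,6-dimethyloct-2-en-7-yn-1-ol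
Product: 27 (3S,6E)-8-bromo-3,7-dimethyloct-6-en-1-yne
Conditions: CBr4, PPh3, CH2Cl2, −20 to 0 °C
Reagents that add atoms: tetrabromomethane, BrC(Br)(Br)Br
Why: Appel bromination of a primary allylic alcohol at low temperature proceeds by direct displacement, without allylic transposition or loss of E geometry.

**Step 16**
Reactants: 22 (3S)-4-bromo-2,3-dimethylbut-1-ene; 27 (3S,6E)-8-bromo-3,7-dimethyloct-6-en-1-yne
Product: 29 (3S,6E,10R)-3,7,10,11-tetramethyldodeca-6,11-dien-1-yne, via Grignard reagent 28 (not isolated)
Conditions: 22, Mg, THF, 23 °C; then added slowly (1.5 equiv) to 27, Li2CuCl4 (5 mol %), THF, −78 to −30 °C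
Reagents that add atoms: none
Why: Copper-catalysed coupling of a primary alkyl Grignard reagent with a primary allylic bromide occurs at the unsubstituted α-carbon with retention of the E geometry. At −78 °C the substitution should outrun deprotonation of the acetylenic C–H, and an acetylide on copper is a non-transferable ligand in any case. The C16 centre is β to magnesium and is not involved.

**Step 17**
Reactants: 29 (3S,6E,10R)-3,7,10,11-tetramethyldodeca-6,11-dien-1-yne; 15 diethyl (2E)-3-methyl-5-[(1S,3S)-2,2,3-trimethyl-6-methylidenecyclohexyl]pent-2-en-1-yl phosphate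
Product: 31 (3S,4E,6S,9E,13R)-3,6,10,13,14-pentamethyl-3-{2-[(1S,3S)-2,2,3-trimethyl-6-methylidenecyclohexyl]ethyl}pentadeca-1,4,9,14-tetraene (target), via alkenylalane 30 (not isolated)
Conditions: 29 (1.6 equiv), i-Bu2AlH (1.5 equiv), hexanes, 55 °C; then 15 (1.0 equiv), CuCl2·2H2O (5 mol %), chiral sulfonate-bearing imidazolinium salt (N-heterocyclic carbene precursor, 6 mol %), THF, −15 °C
Reagents that add atoms: none
Why: i-Bu2AlH adds syn and anti-Markovnikov across the terminal alkyne of 29 only, giving the (E)-alkenylalane 30; the 1,1-disubstituted and trisubstituted alkenes do not hydroaluminate at 55 °C. The alane deprotonates the imidazolinium salt and reduces the copper salt, and the alkenyl group passes to the chiral carbene–copper complex, whose sulfonate arm bridges aluminium and copper. The alkenylcopper adds to C3 of phosphate 15 anti to the leaving group to give a trivalent copper allyl, and reductive elimination forms the C3–C5 bond while the double bond moves to C1=C2. The closest known reaction type is the carbene–copper-catalysed enantioselective allylic substitution of E-trisubstituted allylic phosphates with alkenyl(diisobutyl)aluminium reagents, which gives quaternary carbons bearing a vinyl and an E-alkenyl group from geranyl-type phosphates. No ring is closed. The one new stereocentre, C3, is set by the catalyst: the ligand enantiomer is chosen to deliver the alkenyl group to the face of the E-alkene that gives (S), and the existing centres are too remote (C7 is γ to the metal, C1′ is four bonds from C3) to interfere. The step needs SN2′ over SN2 selectivity (secured by the phosphate leaving group and the bidentate sulfonate carbene–copper catalyst), transfer of alkenyl in preference to isobutyl (faster for the sp2 carbon), and retention of the E geometry (hydroalumination and transmetalation are both stereospecific). Neither partner carries a protic or Lewis-basic group, and the other alkenes are inert to the alkenylcopper.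

## Compound list

1 | 3,4-dimethylanisole | COc1ccc(C)c(C)c1 | starting material
2 | 1-methoxy-4,5-dimethylcyclohexa-1,4-diene | COC1=CCC(C)=C(C)C1 | intermediate (not isolated)
3 | 3,4-dimethylcyclohex-3-en-1-one | O=C1CCC(C)=C(C)C1 | intermediate
4 | (4S)-3,4-dimethylcyclohex-2-en-1-one | O=C1CC[C@H](C)C(C)=C1 | intermediate
5 | lithium (4S)-3,3,4-trimethylcyclohex-1-en-1-olate | [Li]OC1=CC(C)(C)[C@@H](C)CC1 | intermediate (not isolated)
6 | (4S)-3,3,4-trimethylcyclohex-1-en-1-yl trifluoromethanesulfonate | FC(F)(F)S(=O)(=O)OC1=CC(C)(C)[C@@H](C)CC1 | intermediate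
7 | trimethyl{[(4S)-3,3,4-trimethylcyclohex-1-en-1-yl]methyl}silane | C[Si](C)(C)CC1=CC(C)(C)[C@@H](C)CC1 | intermediate
8 | but-3-en-2-one | CC(=O)C=C | starting material
9 | trichlorotitanium enolate of ketone 10 | CC(O[Ti](Cl)(Cl)Cl)=CC[C@H]1C(=C)CC[C@H](C)C1(C)C | intermediate (not isolated)
10 | 4-[(1S,3S)-2,2,3-trimethyl-6-methylidenecyclohexyl]butan-2-one | CC(=O)CC[C@H]1C(=C)CC[C@H](C)C1(C)C | intermediate
11 | diethyl 4-[(1S,3S)-2,2,3-trimethyl-6-methylidenecyclohexyl]but-1-en-2-yl phosphate | C=C(OP(=O)(OCC)OCC)CC[C@H]1C(=C)CC[C@H](C)C1(C)C | intermediate (not isolated)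
12 | 4-[(1S,3S)-2,2,3-trimethyl-6-methylidenecyclohexyl]but-1-yne | C#CCC[C@H]1C(=C)CC[C@H](C)C1(C)C | intermediate
13 | dimethyl{(1E)-2-methyl-4-[(1S,3S)-2,2,3-trimethyl-6-methylidenecyclohexyl]but-1-en-1-yl}alane | C[Al](C)/C=C(\C)CC[C@H]1C(=C)CC[C@H](C)C1(C)C | intermediate (not isolated)
14 | (2E)-3-methyl-5-[(1S,3S)-2,2,3-trimethyl-6-methylidenecyclohexyl]pent-2-en-1-ol | OC/C=C(\C)CC[C@H]1C(=C)CC[C@H](C)C1(C)C | intermediate
15 | diethyl (2E)-3-methyl-5-[(1S,3S)-2,2,3-trimethyl-6-methylidenecyclohexyl]pent-2-en-1-yl phosphate | CCOP(=O)(OCC)OC/C=C(\C)CC[C@H]1C(=C)CC[C@H](C)C1(C)C | intermediate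
16 | (4S)-4-benzyl-1,3-oxazolidin-2-one | O=C1N[C@@H](Cc2ccccc2)CO1 | starting material
17 | 3-methylbut-2-enoyl chloride | CC(C)=CC(Cl)=O | starting material
18 | (4S)-4-benzyl-3-(3-methylbut-2-enoyl)-1,3-oxazolidin-2-one | CC(C)=CC(=O)N1[C@@H](Cc2ccccc2)COC1=O | intermediate
19 | sodium Z-dienolate of imide 18 | C=C(C)/C=C(\O[Na])N1[C@@H](Cc2ccccc2)COC1=O | intermediate (not isolated)
20 | (4S)-4-benzyl-3-[(2S)-2,3-dimethylbut-3-enoyl]-1,3-oxazolidin-2-one | C=C(C)[C@H](C)C(=O)N1[C@@H](Cc2ccccc2)COC1=O | intermediate
21 | (2S)-2,3-dimethylbut-3-en-1-ol | C=C(C)[C@H](C)CO | intermediate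
22 | (3S)-4-bromo-2,3-dimethylbut-1-ene | C=C(C)[C@H](C)CBr | intermediate
23 | (S)-citronellal, (3S)-3,7-dimethyloct-6-enal | O=CC[C@@H](C)CCC=C(C)C | starting material
24 | (3S)-3,7-dimethylocta-1,6-dien-1-yl nonafluorobutane-1-sulfonate | FC(F)(F)C(F)(F)C(F)(F)C(F)(F)S(=O)(=O)OC=C[C@@H](C)CCC=C(C)C | intermediate (not isolated)
25 | (3S)-3,7-dimethyloct-6-en-1-yne | C#C[C@@H](C)CCC=C(C)C | intermediate
26 | (2E,6S)-2,6-dimethyloct-2-en-7-yn-1-ol | C#C[C@@H](C)CC/C=C(\C)CO | intermediate
27 | (3S,6E)-8-bromo-3,7-dimethyloct-6-en-1-yne | C#C[C@@H](C)CC/C=C(\C)CBr | intermediate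
28 | [(2S)-2,3-dimethylbut-3-en-1-yl]magnesium bromide | C=C(C)[C@H](C)C[Mg]Br | intermediate (not isolated)
29 | (3S,6E,10R)-3,7,10,11-tetramethyldodeca-6,11-dien-1-yne | C#C[C@@H](C)CC/C=C(\C)CC[C@@H](C)C(C)=C | intermediate
30 | bis(2-methylpropyl)[(1E,3S,6E,10R)-3,7,10,11-tetramethyldodeca-1,6,11-trien-1-yl]alane | CC(C)C[Al](CC(C)C)/C=C/[C@@H](C)CC/C=C(\C)CC[C@@H](C)C(C)=C | intermediate (not isolated)
31 | (3S,4E,6S,9E,13R)-3,6,10,13,14-pentamethyl-3-{2-[(1S,3S)-2,2,3-trimethyl-6-methylidenecyclohexyl]ethyl}pentadeca-1,4,9,14-tetraene | C=C[C@@](C)(/C=C/[C@@H](C)CC/C=C(\C)CC[C@@H](C)C(=C)C)CC[C@H]1C(=C)CC[C@H](C)C1(C)C | target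

## Step count and least certain steps

Total step count: 17. Longest linear sequence: 9 steps (steps 1–8, then step 17). The chain half takes 4 steps (13–16) plus a 4-step side branch (9–12).

**Step 17 (key step).**
- What may go wrong: poor facial discrimination at C3, because the two γ-substituents (methyl and a primary alkyl chain) differ only modestly and the nucleophile is α-branched; erosion of SN2′ selectivity towards direct substitution; competing transfer of isobutyl or hydride; deprotonation instead of hydroalumination of the alkyne.
- Fallback (sets out from 14 and 29, returns at 31): it keeps the C3–C5 bond but makes it stereospecific instead of catalyst-controlled. Sharpless epoxidation of 14 (Ti(OiPr)4, D-(−)-diethyl tartrate, t-BuOOH, 4 Å sieves, CH2Cl2, −20 °C) should give the (2R,3R)-epoxy alcohol F1. Lithiation of 29 with n-BuLi and transmetalation with Et2AlCl give the diethylalkynylalane F2. Hydroxyl-directed organoaluminium opening of F1 by F2 at the fully substituted C3, with inversion, should give the alkynyl diol F3. Deoxygenation of the vicinal diol (I2, PPh3, imidazole, toluene, 80 °C) gives the vinyl group of enyne F4. Dissolving-metal reduction (Na, NH3(l), THF, −78 °C) then turns the C5≡C6 alkyne into the E-alkene of 31.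

**Step 5.**
- What may go wrong: slow attack at the ring carbon next to the quaternary centre, so that protodesilylation of 7 takes over; incomplete trans selectivity; Lewis-acid-induced migration of the new exocyclic alkene or Prins-type closure onto the ketone.
- Fallback (sets out from 6, returns at 12): it forms the same bond intramolecularly by a Claisen rearrangement. Methoxycarbonylation of 6 (Pd(OAc)2, PPh3, CO, MeOH, Et3N, DMF) gives methyl (4S)-3,3,4-trimethylcyclohex-1-ene-1-carboxylate F5. Reduction with i-Bu2AlH gives [(4S)-3,3,4-trimethylcyclohex-1-en-1-yl]methanol F6. Johnson–Claisen rearrangement (MeC(OEt)3, EtCO2H cat., 140 °C) should give ethyl 2-[(1S,3S)-2,2,3-trimethyl-6-methylidenecyclohexyl]acetate F7, with the same facial preference as in step 5. LiAlH4 reduction gives 2-[(1S,3S)-2,2,3-trimethyl-6-methylidenecyclohexyl]ethan-1-ol F8. Iodination (I2, PPh3, imidazole) gives the primary iodide F9. Displacement with lithium acetylide–ethylenediamine complex in DMSO gives 12.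

**Step 2.**
- What may go wrong: lower enantioselectivity for a substrate whose β,γ-alkene is tetrasubstituted; uncatalysed isomerisation; erosion of the product by reversible dienamine formation.
- Fallback (sets out from 3, returns at 4): isomerisation of 3 with DBU gives racemic 3,4-dimethylcyclohex-2-en-1-one F10. This is resolved by preparative chromatography on a chiral stationary phase; the unwanted enantiomer is racemised with base through the extended enolate and recycled.

**Step 13.**
- What may go wrong: aldol self-condensation of citronellal competing with O-sulfonylation; incomplete elimination; base-induced propargyl–allene isomerisation that would erode C7.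
- Fallback (sets out from 23, returns at 25): remove one carbon and put one back. Silylation of 23 (Me3SiCl, Et3N, NaI, MeCN) gives the enol ether {[(3S)-3,7-dimethylocta-1,6-dien-1-yl]oxy}trimethylsilane F11. Selective ozonolysis of the electron-rich enol ether (1 equiv O3, CH2Cl2, −78 °C; Me2S) gives (2S)-2,6-dimethylhept-5-enal F12. Ohira–Bestmann homologation (dimethyl (1-diazo-2-oxopropyl)phosphonate, K2CO3, MeOH, 0 °C) gives 25.

**Step 16.**
- What may go wrong: deprotonation of the acetylenic C–H by 28, which consumes the reagent; attack at the γ-carbon giving the branched isomer; partial loss of E geometry; rearrangement of the homoallylic Grignard reagent through its cyclopropylcarbinyl form.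
- Fallback (sets out from 27 and 21, returns at 29): reverse the polarity at C14. Reaction of 27 with PhSO2Na in DMF gives the allylic sulfone {[(2E,6S)-2,6-dimethyloct-2-en-7-yn-1-yl]sulfonyl}benzene F13. Alcohol 21 is converted (I2, PPh3, imidazole) into (3S)-4-iodo-2,3-dimethylbut-1-ene F14. The α-sulfonyl carbanion of F13 (n-BuLi, THF/DMPU, −78 °C) is alkylated with F14 to give the sulfone F15, epimeric at the sulfonyl carbon. Reductive desulfonylation (Pd(dppp)Cl2 cat., LiBHEt3, THF) gives 29.

## Further compounds

F1 | step 17 | [(2R,3R)-3-methyl-3-{2-[(1S,3S)-2,2,3-trimethyl-6-methylidenecyclohexyl]ethyl}oxiran-2-yl]methanol | OC[C@H]1O[C@]1(C)CC[C@H]2C(=C)CC[C@H](C)C2(C)C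
F2 | step 17 | diethyl[(3S,6E,10R)-3,7,10,11-tetramethyldodeca-6,11-dien-1-yn-1-yl]alane | CC[Al](CC)C#C[C@@H](C)CC/C=C(\C)CC[C@@H](C)C(C)=C
F3 | step 17 | (2S,3R)-3-methyl-3-[(3S,6E,10R)-3,7,10,11-tetramethyldodeca-6,11-dien-1-yn-1-yl]-5-[(1S,3S)-2,2,3-trimethyl-6-methylidenecyclohexyl]pentane-1,2-diol | OC[C@@H](O)[C@@](C)(C#C[C@@H](C)CC/C=C(\C)CC[C@@H](C)C(C)=C)CC[C@H]1C(=C)CC[C@H](C)C1(C)C
F4 | step 17 | (3S,6S,9E,13R)-3,6,10,13,14-pentamethyl-3-{2-[(1S,3S)-2,2,3-trimethyl-6-methylidenecyclohexyl]ethyl}pentadeca-1,9,14-trien-4-yne | C=C[C@@](C)(C#C[C@@H](C)CC/C=C(\C)CC[C@@H](C)C(C)=C)CC[C@H]1C(=C)CC[C@H](C)C1(C)C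
F5 | step 5 | methyl (4S)-3,3,4-trimethylcyclohex-1-ene-1-carboxylate | COC(=O)C1=CC(C)(C)[C@@H](C)CC1
F6 | step 5 | [(4S)-3,3,4-trimethylcyclohex-1-en-1-yl]methanol | OCC1=CC(C)(C)[C@@H](C)CC1
F7 | step 5 | ethyl 2-[(1S,3S)-2,2,3-trimethyl-6-methylidenecyclohexyl]acetate | CCOC(=O)C[C@H]1C(=C)CC[C@H](C)C1(C)C
F8 | step 5 | 2-[(1S,3S)-2,2,3-trimethyl-6-methylidenecyclohexyl]ethan-1-ol | OCC[C@H]1C(=C)CC[C@H](C)C1(C)C
F9 | step 5 | 2-[(1S,3S)-2,2,3-trimethyl-6-methylidenecyclohexyl]ethyl iodide | ICC[C@H]1C(=C)CC[C@H](C)C1(C)C
F10 | step 2 | racemic 3,4-dimethylcyclohex-2-en-1-one | O=C1CCC(C)C(C)=C1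
F11 | step 13 | {[(3S)-3,7-dimethylocta-1,6-dien-1-yl]oxy}trimethylsilane (E/Z mixture) | C[Si](C)(C)OC=C[C@@H](C)CCC=C(C)C
F12 | step 13 | (2S)-2,6-dimethylhept-5-enal | O=C[C@@H](C)CCC=C(C)C
F13 | step 16 | {[(2E,6S)-2,6-dimethyloct-2-en-7-yn-1-yl]sulfonyl}benzene | C#C[C@@H](C)CC/C=C(\C)CS(=O)(=O)c1ccccc1
F14 | step 16 | (3S)-4-iodo-2,3-dimethylbut-1-ene | C=C(C)[C@H](C)CI
F15 | step 16 | {[(3S,6E,10R)-3,7,10,11-tetramethyldodeca-6,11-dien-1-yn-8-yl]sulfonyl}benzene (epimers at C8) | C#C[C@@H](C)CC/C=C(\C)C(C[C@@H](C)C(C)=C)S(=O)(=O)c1ccccc1
A1 | alternative 1 | (3E,5S,6S,9E,13R)-3,6,10,13,14-pentamethyl-1-[(1S,3S)-2,2,3-trimethyl-6-methylidenecyclohexyl]pentadeca-3,9,14-trien-5-ol | C/C(CC[C@H]1C(=C)CC[C@H](C)C1(C)C)=C\[C@@H](O)[C@@H](C)CC/C=C(\C)CC[C@@H](C)C(C)=C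
A2 | alternative 1 | ethyl (3S,4E,6S,9E,13R)-3,6,10,13,14-pentamethyl-3-{2-[(1S,3S)-2,2,3-trimethyl-6-methylidenecyclohexyl]ethyl}pentadeca-4,9,14-trienoate | CCOC(=O)C[C@@](C)(/C=C/[C@@H](C)CC/C=C(\C)CC[C@@H](C)C(C)=C)CC[C@H]1C(=C)CC[C@H](C)C1(C)C
A3 | alternative 1 | (2S,5E,9R)-2,6,9,10-tetramethylundeca-5,10-dienal | O=C[C@@H](C)CC/C=C(\C)CC[C@@H](C)C(C)=C
A4 | alternative 2 | (2S)-2-ethenyl-2-methyl-4-[(1S,3S)-2,2,3-trimethyl-6-methylidenecyclohexyl]butanal | C=C[C@@](C)(C=O)CC[C@H]1C(=C)CC[C@H](C)C1(C)C
A5 | alternative 2 | 1-phenyl-5-{[(2S,5E,9R)-2,6,9,10-tetramethylundeca-5,10-dien-1-yl]sulfonyl}-1H-tetrazole | O=S(=O)(C[C@@H](C)CC/C=C(\C)CC[C@@H](C)C(C)=C)c1nnnn1-c1ccccc1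
A6 | alternative 3 | (3S,4E,6S,9E,13R)-3,6,10,13,14-pentamethyl-3-[(3E,7S)-4,7,8-trimethylnona-3,8-dien-1-yl]pentadeca-1,4,9,14-tetraene | C=C[C@@](C)(/C=C/[C@@H](C)CC/C=C(\C)CC[C@@H](C)C(C)=C)CC/C=C(\C)CC[C@H](C)C(C)=C
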